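## Retrosynthetic overview

1. Target 27 ⇐ octabenzyl ether 26 by global hydrogenolysis of eight benzyl ethers.
2. 26 ⇐ dihydrofuran 25 + diazonium salt 20 + boronic acid 17 by a new palladium-catalysed three-component syn-1,2-diarylation across C3=C4, which forms both C–aryl bonds and sets C3 and C4 of the oxolane.
3. 25 ⇐ 2,3-dihydrofuran 23 + two equivalents of aryl triflate 22 by two asymmetric Mizoroki–Heck arylations, which set C2 and C5.
4. 17 ⇐ bromide 14 ⇐ cis isomer 13 ⇐ hydrazone 11 of diaryl ketone 10: the dihydrobenzofuran ring is closed by an enantioselective rhodium-carbene C–H insertion and C2 is then epimerised to trans. Ketone 10 and salt 20 both come from 1,3-bis(benzyloxy)-5-bromobenzene 2.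
5. Ring order: the dihydrobenzofuran ring is formed first (step 8); the oxolane ring is carried from 23 and becomes fully substituted in step 16.

Assumption: the catalyst enantiomers named in steps 8, 14 and 15 follow the sense of induction known for the parent substrates; if a sense proves opposite, the mirror-image catalyst is used.

## Route

Step 1
Reactants: 1 5-bromobenzene-1,3-diol
Product: 2 1,3-bis(benzyloxy)-5-bromobenzene
Conditions: BnBr, K2CO3, DMF, 60 °C
Reagents that add atoms: benzyl bromide (BrCc1ccccc1)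
Why: Williamson ether synthesis on both phenols; no stereocentre.

Step 2
Reactants: 2 1,3-bis(benzyloxy)-5-bromobenzene
Product: 4 2,4-bis(benzyloxy)-6-bromobenzaldehyde, via iminium dichlorophosphate 3 (not isolated)
Conditions: POCl3, DMF, 0 → 80 °C; then aq. NaOAc
Reagents that add atoms: N,N-dimethylformamide (CN(C)C=O); water (O)
Why: Vilsmeier–Haack formylation, which attacks the ring position para to one benzyloxy group and next to bromine rather than the more crowded position between the two ethers.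

Step 3
Reactants: 4 2,4-bis(benzyloxy)-6-bromobenzaldehyde
Product: 5 4-(benzyloxy)-2-bromo-6-hydroxybenzaldehyde
Conditions: MgBr2·OEt2, toluene/Et2O, 80 °C; then 1 M HCl
Reagents that add atoms: none
Why: Chelation-controlled O-debenzylation: magnesium bridges the aldehyde oxygen and the ortho ether oxygen, so bromide removes only the ortho benzyl group.

Step 4
Reactants: 5 4-(benzyloxy)-2-bromo-6-hydroxybenzaldehyde; 6 1-(benzyloxy)-4-(chloromethyl)benzene
Product: 7 4-(benzyloxy)-2-{[4-(benzyloxy)phenyl]methoxy}-6-bromobenzaldehyde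
Conditions: K2CO3, NaI (cat.), DMF, 50 °C
Reagents that add atoms: none
Why: Williamson etherification of the free phenol with the benzylic chloride; it installs the benzylic CH2 that becomes C2 of the dihydrobenzofuran.

Step 5
Reactants: 7 4-(benzyloxy)-2-{[4-(benzyloxy)phenyl]methoxy}-6-bromobenzaldehyde; 2 1,3-bis(benzyloxy)-5-bromobenzene
Product: 9 [4-(benzyloxy)-2-{[4-(benzyloxy)phenyl]methoxy}-6-bromophenyl][3,5-bis(benzyloxy)phenyl]methanol (racemic), via arylmagnesium bromide 8 (not isolated)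
Conditions: 2, Mg, I2 (cat.), THF, 50 °C; then 7, −40 → 0 °C; then sat. aq. NH4Cl
Reagents that add atoms: none
Why: Grignard addition to the aldehyde; the aryl bromide of 7 is inert at low temperature, and the new carbinol centre is racemic and erased in step 6.

Step 6
Reactants: 9 [4-(benzyloxy)-2-{[4-(benzyloxy)phenyl]methoxy}-6-bromophenyl][3,5-bis(benzyloxy)phenyl]methanol
Product: 10 [4-(benzyloxy)-2-{[4-(benzyloxy)phenyl]methoxy}-6-bromophenyl][3,5-bis(benzyloxy)phenyl]methanone
Conditions: MnO2 (excess), CH2Cl2, rt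
Reagents that add atoms: none
Why: Oxidation of a doubly benzylic alcohol by MnO2; benzyl ethers and the aryl bromide are untouched.

Step 7
Reactants: 10 [4-(benzyloxy)-2-{[4-(benzyloxy)phenyl]methoxy}-6-bromophenyl][3,5-bis(benzyloxy)phenyl]methanone
Product: 11 the hydrazone of ketone 10 (E/Z mixture)
Conditions: N2H4·H2O (excess), AcOH (cat.), EtOH, 80 °C, sealed tube
Reagents that add atoms: hydrazine (NN)
Why: Hydrazone condensation; excess hydrazine and heat offset the two ortho substituents, and the E/Z ratio is irrelevant.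

Step 8
Reactants: 11 the hydrazone of ketone 10
Product: 13 (2S,3R)-6-(benzyloxy)-2-[4-(benzyloxy)phenyl]-3-[3,5-bis(benzyloxy)phenyl]-4-bromo-2,3-dihydro-1-benzofuran (2,3-cis), via diazo compound 12 (not isolated)
Conditions: MnO2, CH2Cl2, 0 °C; filter; Rh2(R-PTAD)4 (1 mol %), CH2Cl2, 0 °C → rt
Reagents that add atoms: none
Why: Oxidation of the hydrazone to the diaryl diazo compound, then dirhodium-carbene 1,5-C–H insertion into the adjacent benzylic ether C–H bond (donor/donor carbene insertion) closes the ring as the 2,3-cis isomer; the chiral carboxylate ligands (PTAD = (1-adamantyl)(phthalimido)acetate) set C3 as R and with it C2 as S.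

Step 9
Reactants: 13 (2S,3R)-6-(benzyloxy)-2-[4-(benzyloxy)phenyl]-3-[3,5-bis(benzyloxy)phenyl]-4-bromo-2,3-dihydro-1-benzofuran
Product: 14 (2R,3R)-6-(benzyloxy)-2-[4-(benzyloxy)phenyl]-3-[3,5-bis(benzyloxy)phenyl]-4-bromo-2,3-dihydro-1-benzofuran (2,3-trans)
Conditions: TFA (5 equiv), CH2Cl2, 0 °C → rt
Reagents that add atoms: none
Why: Acid-catalysed epimerisation: reversible ionisation of the C2–O bond to the para-benzyloxy-stabilised benzylic cation and re-closure gives the thermodynamically preferred trans isomer, inverting C2 to R while C3 is untouched.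

Step 10
Reactants: 14 (2R,3R)-6-(benzyloxy)-2-[4-(benzyloxy)phenyl]-3-[3,5-bis(benzyloxy)phenyl]-4-bromo-2,3-dihydro-1-benzofuran
Product: 17 [(2R,3R)-6-(benzyloxy)-2-[4-(benzyloxy)phenyl]-3-[3,5-bis(benzyloxy)phenyl]-2,3-dihydro-1-benzofuran-4-yl]boronic acid, via aryllithium 15 (not isolated), via lithium aryl(triisopropoxy)borate 16 (not isolated)
Conditions: B(Oi-Pr)3, n-BuLi, THF, −78 °C (in-situ quench); then 1 M HCl, 0 °C
Reagents that add atoms: triisopropyl borate (CC(C)OB(OC(C)C)OC(C)C); water (O)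
Why: Bromine–lithium exchange with immediate trapping by the borate and hydrolysis (lithiation–borylation); the stereocentres are not involved.

Step 11
Reactants: 2 1,3-bis(benzyloxy)-5-bromobenzene
Product: 19 3,5-bis(benzyloxy)aniline, via N,N-bis(trimethylsilyl)aniline 18 (not isolated)
Conditions: Pd2(dba)3 (1 mol %), P(t-Bu)3 (2 mol %), LiN(SiMe3)2, toluene, rt; then MeOH, K2CO3 (cat.)
Reagents that add atoms: lithium bis(trimethylsilyl)amide, LiN(SiMe3)2 ([Li]N([Si](C)(C)C)[Si](C)(C)C)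
Why: Buchwald–Hartwig amination with the silylamide as ammonia surrogate, then methanolysis of the N–Si bonds.

Step 12
Reactants: 19 3,5-bis(benzyloxy)aniline
Product: 20 3,5-bis(benzyloxy)benzenediazonium tetrafluoroborate
Conditions: NaNO2, HBF4 (48 % aq.), THF/H2O, 0 °C; precipitate with Et2O
Reagents that add atoms: sodium nitrite, NaNO2 ([Na+].[O-]N=O); tetrafluoroboric acid ([H+].F[B-](F)(F)F)
Why: Diazotisation in strong acid, where the protonated aniline cannot azo-couple; the salt is isolable.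

Step 13
Reactants: 21 4-(benzyloxy)phenol
Product: 22 4-(benzyloxy)phenyl trifluoromethanesulfonate
Conditions: Tf2O, pyridine, CH2Cl2, 0 °C
Reagents that add atoms: trifluoromethanesulfonic anhydride (O=S(=O)(OS(=O)(=O)C(F)(F)F)C(F)(F)F)
Why: O-Sulfonylation of the phenol to give the electrophile for the cationic Heck pathway.

Step 14
Reactants: 22 4-(benzyloxy)phenyl trifluoromethanesulfonate; 23 2,3-dihydrofuran
Product: 24 (2S)-2-[4-(benzyloxy)phenyl]-2,3-dihydrofuran
Conditions: Pd(OAc)2 (3 mol %), (S)-BINAP (6 mol %), 1,8-bis(dimethylamino)naphthalene, 23 (5 equiv), benzene, 40 °C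
Reagents that add atoms: none
Why: Asymmetric Mizoroki–Heck arylation at the enol-ether carbon by a cationic aryl–palladium–BINAP complex, which sets C2 as S by catalyst control; hydride re-insertion moves the double bond into the enol-ether position needed for step 15.

Step 15
Reactants: 24 (2S)-2-[4-(benzyloxy)phenyl]-2,3-dihydrofuran; 22 4-(benzyloxy)phenyl trifluoromethanesulfonate
Product: 25 (2S,5S)-2,5-bis[4-(benzyloxy)phenyl]-2,5-dihydrofuran (trans, C2-symmetric)
Conditions: Pd2(dba)3 (3 mol %), (R)-t-Bu-PHOX (7 mol %), i-Pr2NEt, THF, 70 °C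
Reagents that add atoms: none
Why: Second Mizoroki–Heck arylation at the enol-ether carbon C5, with the aryl delivered to the face opposite the C2 aryl (substrate bias reinforced by the ligand) to give the trans (2S,5S) product; the phosphinooxazoline ligand releases the palladium hydride before the double bond can migrate.

Step 16
Reactants: 25 (2S,5S)-2,5-bis[4-(benzyloxy)phenyl]-2,5-dihydrofuran; 20 3,5-bis(benzyloxy)benzenediazonium tetrafluoroborate; 17 [(2R,3R)-6-(benzyloxy)-2-[4-(benzyloxy)phenyl]-3-[3,5-bis(benzyloxy)phenyl]-2,3-dihydro-1-benzofuran-4-yl]boronic acid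
Product: 26 (2R,3R)-6-(benzyloxy)-2-[4-(benzyloxy)phenyl]-3-[3,5-bis(benzyloxy)phenyl]-4-{(2S,3S,4R,5S)-2,5-bis[4-(benzyloxy)phenyl]-4-[3,5-bis(benzyloxy)phenyl]oxolan-3-yl}-2,3-dihydro-1-benzofuran
Conditions: Pd2(dba)3 (5 mol %), 2,6-di-tert-butyl-4-methylpyridine (2 equiv), t-BuOH/THF, 0 → 20 °C; 25 (1.5 equiv), 20 (1.5 equiv), 17 (1.0 equiv, added over 4 h); aqueous work-up
Reagents that add atoms: none
Why: Proposed new method: a palladium-catalysed three-component syn-1,2-diarylation of an unstrained 2,5-dihydrofuran, in which the cationic aryl–palladium formed from 20 and zerovalent palladium (loss of N2) inserts into the C3=C4 bond of C2-symmetric 25 (its two alkene faces are equivalent) with the aryl going to the less hindered terminus C4, anti to the C5 aryl, and palladium to C3 beside the syn C2 aryl; the resulting σ-alkylpalladium has no syn β-hydrogen (both β-hydrogens lie on the opposite face), so Heck termination is blocked and it survives to transmetalate with the slowly added, hindered boronic acid 17 and reductively eliminate with retention, placing both new aryls on one face and giving the 2,3-cis-3,4-cis-4,5-trans (2S,3S,4R,5S) oxolane; the closest known reaction types are the three-component aryl halide/arylboronic acid vicinal diarylation of norbornene and the Heck–Matsuda/Suzuki 1,2-diarylation of terminal alkenes and 1,3-dienes.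

Step 17
Reactants: 26 the octabenzyl ether
Product: 27 (2R,3R)-3-(3,5-dihydroxyphenyl)-4-[(2S,3S,4R,5S)-4-(3,5-dihydroxyphenyl)-2,5-bis(4-hydroxyphenyl)oxolan-3-yl]-2-(4-hydroxyphenyl)-2,3-dihydro-1-benzofuran-6-ol (CNP0202577.3)
Conditions: H2 (1 atm), Pd(OH)2/C, THF/MeOH, rt
Reagents that add atoms: none
Why: Hydrogenolysis of the eight aryl benzyl ethers; the hindered cyclic benzylic C–O bonds of the oxolane and dihydrobenzofuran are cleaved far more slowly (as in debenzylation of flavans and 2,5-diaryl oxolane lignans), and no stereocentre is touched.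

## Compound list

1 | 5-bromobenzene-1,3-diol | Oc1cc(O)cc(Br)c1 | starting material
2 | 1,3-bis(benzyloxy)-5-bromobenzene | Brc1cc(OCc2ccccc2)cc(OCc2ccccc2)c1 | intermediate
3 | N-{[2,4-bis(benzyloxy)-6-bromophenyl]methylidene}-N-methylmethanaminium dichlorophosphate | C[N+](C)=Cc1c(Br)cc(OCc2ccccc2)cc1OCc1ccccc1.[O-]P(Cl)(Cl)=O | intermediate
4 | 2,4-bis(benzyloxy)-6-bromobenzaldehyde | O=Cc1c(Br)cc(OCc2ccccc2)cc1OCc1ccccc1 | intermediate
5 | 4-(benzyloxy)-2-bromo-6-hydroxybenzaldehyde | O=Cc1c(Br)cc(OCc2ccccc2)cc1O | intermediate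
6 | 1-(benzyloxy)-4-(chloromethyl)benzene | ClCc1ccc(OCc2ccccc2)cc1 | starting material
7 | 4-(benzyloxy)-2-{[4-(benzyloxy)phenyl]methoxy}-6-bromobenzaldehyde | O=Cc1c(Br)cc(OCc2ccccc2)cc1OCc1ccc(OCc2ccccc2)cc1 | intermediate
8 | [3,5-bis(benzyloxy)phenyl]magnesium bromide | Br[Mg]c1cc(OCc2ccccc2)cc(OCc2ccccc2)c1 | intermediate
9 | [4-(benzyloxy)-2-{[4-(benzyloxy)phenyl]methoxy}-6-bromophenyl][3,5-bis(benzyloxy)phenyl]methanol (racemic) | OC(c1cc(OCc2ccccc2)cc(OCc2ccccc2)c1)c1c(Br)cc(OCc2ccccc2)cc1OCc1ccc(OCc2ccccc2)cc1 | intermediate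
10 | [4-(benzyloxy)-2-{[4-(benzyloxy)phenyl]methoxy}-6-bromophenyl][3,5-bis(benzyloxy)phenyl]methanone | O=C(c1cc(OCc2ccccc2)cc(OCc2ccccc2)c1)c1c(Br)cc(OCc2ccccc2)cc1OCc1ccc(OCc2ccccc2)cc1 | intermediate
11 | hydrazone of ketone 10 (E/Z mixture) | NN=C(c1cc(OCc2ccccc2)cc(OCc2ccccc2)c1)c1c(Br)cc(OCc2ccccc2)cc1OCc1ccc(OCc2ccccc2)cc1 | intermediate
12 | diazo compound from 11: [4-(benzyloxy)-2-{[4-(benzyloxy)phenyl]methoxy}-6-bromophenyl][3,5-bis(benzyloxy)phenyl]diazomethane | [N-]=[N+]=C(c1cc(OCc2ccccc2)cc(OCc2ccccc2)c1)c1c(Br)cc(OCc2ccccc2)cc1OCc1ccc(OCc2ccccc2)cc1 | intermediate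
13 | (2S,3R)-6-(benzyloxy)-2-[4-(benzyloxy)phenyl]-3-[3,5-bis(benzyloxy)phenyl]-4-bromo-2,3-dihydro-1-benzofuran (cis) | Brc1cc(OCc2ccccc2)cc2c1[C@@H](c1cc(OCc3ccccc3)cc(OCc3ccccc3)c1)[C@@H](c1ccc(OCc3ccccc3)cc1)O2 | intermediate
14 | (2R,3R)-6-(benzyloxy)-2-[4-(benzyloxy)phenyl]-3-[3,5-bis(benzyloxy)phenyl]-4-bromo-2,3-dihydro-1-benzofuran (trans) | Brc1cc(OCc2ccccc2)cc2c1[C@@H](c1cc(OCc3ccccc3)cc(OCc3ccccc3)c1)[C@H](c1ccc(OCc3ccccc3)cc1)O2 | intermediate
15 | [(2R,3R)-6-(benzyloxy)-2-[4-(benzyloxy)phenyl]-3-[3,5-bis(benzyloxy)phenyl]-2,3-dihydro-1-benzofuran-4-yl]lithium | [Li]c1cc(OCc2ccccc2)cc2c1[C@@H](c1cc(OCc3ccccc3)cc(OCc3ccccc3)c1)[C@H](c1ccc(OCc3ccccc3)cc1)O2 | intermediate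
16 | lithium [(2R,3R)-dihydrobenzofuran-4-yl]tri(propan-2-yloxy)borate derived from 15 | [Li+].CC(C)O[B-](OC(C)C)(OC(C)C)c1cc(OCc2ccccc2)cc2c1[C@@H](c1cc(OCc3ccccc3)cc(OCc3ccccc3)c1)[C@H](c1ccc(OCc3ccccc3)cc1)O2 | intermediate
17 | [(2R,3R)-6-(benzyloxy)-2-[4-(benzyloxy)phenyl]-3-[3,5-bis(benzyloxy)phenyl]-2,3-dihydro-1-benzofuran-4-yl]boronic acid | OB(O)c1cc(OCc2ccccc2)cc2c1[C@@H](c1cc(OCc3ccccc3)cc(OCc3ccccc3)c1)[C@H](c1ccc(OCc3ccccc3)cc1)O2 | intermediate
18 | 3,5-bis(benzyloxy)-N,N-bis(trimethylsilyl)aniline | C[Si](C)(C)N(c1cc(OCc2ccccc2)cc(OCc2ccccc2)c1)[Si](C)(C)C | intermediate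
19 | 3,5-bis(benzyloxy)aniline | Nc1cc(OCc2ccccc2)cc(OCc2ccccc2)c1 | intermediate
20 | 3,5-bis(benzyloxy)benzenediazonium tetrafluoroborate | N#[N+]c1cc(OCc2ccccc2)cc(OCc2ccccc2)c1.F[B-](F)(F)F | intermediate
21 | 4-(benzyloxy)phenol | Oc1ccc(OCc2ccccc2)cc1 | starting material
22 | 4-(benzyloxy)phenyl trifluoromethanesulfonate | O=S(=O)(Oc1ccc(OCc2ccccc2)cc1)C(F)(F)F | intermediate
23 | 2,3-dihydrofuran | C1CC=CO1 | starting material
24 | (2S)-2-[4-(benzyloxy)phenyl]-2,3-dihydrofuran | c1ccccc1COc1ccc([C@@H]2CC=CO2)cc1 | intermediate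
25 | (2S,5S)-2,5-bis[4-(benzyloxy)phenyl]-2,5-dihydrofuran | c1ccccc1COc1ccc([C@H]2O[C@H](c3ccc(OCc4ccccc4)cc3)C=C2)cc1 | intermediate
26 | (2R,3R)-6-(benzyloxy)-2-[4-(benzyloxy)phenyl]-3-[3,5-bis(benzyloxy)phenyl]-4-{(2S,3S,4R,5S)-2,5-bis[4-(benzyloxy)phenyl]-4-[3,5-bis(benzyloxy)phenyl]oxolan-3-yl}-2,3-dihydro-1-benzofuran | c4ccccc4COc1ccc([C@H]2O[C@H](c3ccc(OCc4ccccc4)cc3)[C@@H](c3cc(OCc4ccccc4)cc(OCc4ccccc4)c3)[C@H]2c2cc(OCc4ccccc4)cc3c2[C@@H](c2cc(OCc4ccccc4)cc(OCc4ccccc4)c2)[C@H](c2ccc(OCc4ccccc4)cc2)O3)cc1 | intermediate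
27 | (2R,3R)-3-(3,5-dihydroxyphenyl)-4-[(2S,3S,4R,5S)-4-(3,5-dihydroxyphenyl)-2,5-bis(4-hydroxyphenyl)oxolan-3-yl]-2-(4-hydroxyphenyl)-2,3-dihydro-1-benzofuran-6-ol | Oc1ccc([C@H]2O[C@H](c3ccc(O)cc3)[C@@H](c3cc(O)cc(O)c3)[C@H]2c2cc(O)cc3c2[C@@H](c2cc(O)cc(O)c2)[C@H](c2ccc(O)cc2)O3)cc1 | target

## Summary

Total step count: 17.
Longest linear sequence: 12 steps (1 → 2 → 4 → 5 → 7 → 9 → 10 → 11 → 13 → 14 → 17 → 26 → 27; steps 1–10, 16, 17).

## The three steps most likely to fail

**Step 16 (the proposed diarylation).**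
- Risks: direct biaryl coupling of 20 with 17 before the alkene inserts; ortho C–H palladation of one of the two aryls cis to palladium; ring opening by β-alkoxide elimination; insertion with the opposite regiochemistry, which would give the single other diastereomer.
- Fallback, known chemistry: it sets out from 25 and comes back at 26. Nickel-catalysed syn-arylboration of 25 with bromide 14 and B2pin2 (NiCl2·DME, KOMe, DMA) puts boron on the open carbon and the aryl, delivered through nickel, on the carbon beside the syn aryl. This gives (2R,3R)-6-(benzyloxy)-2-[4-(benzyloxy)phenyl]-3-[3,5-bis(benzyloxy)phenyl]-4-[(2S,3S,4S,5S)-2,5-bis[4-(benzyloxy)phenyl]-4-(4,4,5,5-tetramethyl-1,3,2-dioxaborolan-2-yl)oxolan-3-yl]-2,3-dihydro-1-benzofuran F3.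
- Bromide 2 is converted with n-BuLi at −78 °C into [3,5-bis(benzyloxy)phenyl]lithium F4, which adds to F3 to give the lithium aryl(alkyl)pinacol boronate complex F5.
- N-Bromosuccinimide then triggers the stereoretentive 1,2-migration from boron to the electron-rich aryl ring (metal-free boronate arylation), forming the C4–aryl bond with retention and returning 26.

**Step 8 (diazo formation and C–H insertion next to an ortho bromine), together with the hindered hydrazone formation of step 7.**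
- Risks: slow hydrazone formation on the doubly ortho-substituted ketone, and reduced yield or selectivity of the carbene insertion.
- Fallback: it sets out from ketone 10, bypasses steps 7 to 9 and comes back at 14. The phosphazene base P4-t-Bu deprotonates the benzylic ether CH2, which adds to the ketone and dehydrates (base-mediated benzofuran cyclodehydration) to 6-(benzyloxy)-2-[4-(benzyloxy)phenyl]-3-[3,5-bis(benzyloxy)phenyl]-4-bromo-1-benzofuran F1.
- Ionic hydrogenation with Et3SiH/TFA gives the racemic trans-dihydrobenzofuran, that is 14 together with its mirror image (2S,3S)-6-(benzyloxy)-2-[4-(benzyloxy)phenyl]-3-[3,5-bis(benzyloxy)phenyl]-4-bromo-2,3-dihydro-1-benzofuran F2.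
- Preparative chiral SFC separates the two and returns 14. This costs half the material but needs no carbene chemistry.

**Step 17 (eight-fold debenzylation).**
- Risks: over-reduction of the benzylic C–O bonds of the oxolane or the dihydrobenzofuran.
- Fallback: it sets out from 26 and comes back at 27. The reductive method is replaced by Lewis-acid dealkylation with BCl3 and pentamethylbenzene as benzyl-cation scavenger in CH2Cl2 at −78 °C, which removes the benzyl groups without hydrogen or a metal surface; no new isolated compound is involved.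

## Further compounds

F1 | step 8 | 6-(benzyloxy)-2-[4-(benzyloxy)phenyl]-3-[3,5-bis(benzyloxy)phenyl]-4-bromo-1-benzofuran | Brc1cc(OCc2ccccc2)cc2oc(-c3ccc(OCc4ccccc4)cc3)c(-c3cc(OCc4ccccc4)cc(OCc4ccccc4)c3)c12
F2 | step 8 | (2S,3S)-6-(benzyloxy)-2-[4-(benzyloxy)phenyl]-3-[3,5-bis(benzyloxy)phenyl]-4-bromo-2,3-dihydro-1-benzofuran | Brc1cc(OCc2ccccc2)cc2c1[C@H](c1cc(OCc3ccccc3)cc(OCc3ccccc3)c1)[C@@H](c1ccc(OCc3ccccc3)cc1)O2
F3 | step 16 | (2R,3R)-6-(benzyloxy)-2-[4-(benzyloxy)phenyl]-3-[3,5-bis(benzyloxy)phenyl]-4-[(2S,3S,4S,5S)-2,5-bis[4-(benzyloxy)phenyl]-4-(4,4,5,5-tetramethyl-1,3,2-dioxaborolan-2-yl)oxolan-3-yl]-2,3-dihydro-1-benzofuran | c1ccccc1COc1ccc([C@H]2O[C@H](c3ccc(OCc4ccccc4)cc3)[C@@H](B3OC(C)(C)C(C)(C)O3)[C@H]2c2cc(OCc4ccccc4)cc3c2[C@@H](c2cc(OCc4ccccc4)cc(OCc4ccccc4)c2)[C@H](c2ccc(OCc4ccccc4)cc2)O3)cc1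
F4 | step 16 | [3,5-bis(benzyloxy)phenyl]lithium | [Li]c1cc(OCc2ccccc2)cc(OCc2ccccc2)c1
F5 | step 16 | lithium aryl(alkyl)pinacol boronate complex formed from F3 and F4 | [Li+].c1ccccc1COc1ccc([C@H]2O[C@H](c3ccc(OCc4ccccc4)cc3)[C@@H]([B-]3(OC(C)(C)C(C)(C)O3)c3cc(OCc4ccccc4)cc(OCc4ccccc4)c3)[C@H]2c2cc(OCc4ccccc4)cc3c2[C@@H](c2cc(OCc4ccccc4)cc(OCc4ccccc4)c2)[C@H](c2ccc(OCc4ccccc4)cc2)O3)cc1
F0 | step 17 | none | none
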